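**Retrosynthetic overview** (pyran numbering: O1, C2(Me), C3, C4, C5, C6)
1. Epoxytwinol A comes from its bis(silanol) ether. One operation is cut back through C3–C3′ and C6–C6′ (formal [4+4]), both O1–C2 bonds (retro oxa-6π) and both ring–propenyl bonds (Stille). This leaves two bromo-enals and two propenylstannanes.
2. The bromo-enal keeps its aldehyde carbon at the aldehyde level throughout (masked as a dimethyl acetal). The ketone is masked as a dimethyl ketal, and the carbinol comes from an anti-selective reduction of an epoxy ketone.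
3. The oxirane comes from a tartrate-mediated nucleophilic epoxidation of a bromoquinone monoketal. This is the only external source of chirality.
4. The monoketal comes from oxidative dearomatisation of a 4-methoxyphenol, which is made from 2-bromo-1,4-dimethoxybenzene and DMF.
5. Ring order: the carbocycle is bought as the arene, the oxirane follows in step 4, and the last flask forms both pyrans and then the central cycloocta-1,5-diene.

Assumption: D-(−)-diisopropyl tartrate is taken to deliver the oxirane enantiomer drawn in step 4; if the sense proves opposite, the L-(+)-ester is used and nothing else changes.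

**Step 1**
Reactants: 1 2-bromo-1,4-dimethoxybenzene
Product: 3 2-bromo-3,6-dimethoxybenzaldehyde, via aryllithium 2 (not isolated)
Conditions: LiN(i-Pr)2 (1.1 equiv), THF, −78 °C, 1 h; DMF, −78 to 0 °C; H2O
Reagents that add atoms: N,N-dimethylformamide, CN(C)C=O
Why: Directed ortho-lithiation/formylation: the C–H flanked by Br and OMe is the most acidic, the amide base removes it at −78 °C without Br/Li exchange or aryne formation, and DMF traps the aryllithium; no stereocentre is formed.

**Step 2**
Reactants: 3 2-bromo-3,6-dimethoxybenzaldehyde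
Product: 4 2-bromo-6-hydroxy-3-methoxybenzaldehyde
Conditions: BCl3 (1.1 equiv), CH2Cl2, −78 to 0 °C; H2O
Reagents that add atoms: none
Why: Chelation-controlled Lewis-acid aryl ether cleavage: boron bound to the aldehyde oxygen reaches only the ortho OMe through a six-membered chelate, so the methoxy group next to Br survives.

**Step 3**
Reactants: 4 2-bromo-6-hydroxy-3-methoxybenzaldehyde
Product: 6 3-bromo-2-(dimethoxymethyl)-4,4-dimethoxycyclohexa-2,5-dien-1-one, via phenol acetal 5 (not isolated)
Conditions: HC(OMe)3 (3 equiv), TsOH (2 mol %), MeOH, 40 °C; then PhI(OAc)2 (1.1 equiv), 0 °C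
Reagents that add atoms: trimethyl orthoformate, COC(OC)OC; methanol, CO
Why: Acid-catalysed acetalisation followed by oxidative dearomatisation of a 4-methoxyphenol with a trivalent iodine reagent in MeOH (quinone monoketal synthesis), where the orthoformate keeps the flask dry so the acetal holds and the para-methoxy carbon takes up MeOH; no stereocentre is formed.

**Step 4**
Reactants: 6 3-bromo-2-(dimethoxymethyl)-4,4-dimethoxycyclohexa-2,5-dien-1-one
Product: 7 (1S,6R)-4-bromo-3-(dimethoxymethyl)-5,5-dimethoxy-7-oxabicyclo[4.1.0]hept-3-en-2-one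
Conditions: Ph3COOH, NaN(SiMe3)2, D-(−)-diisopropyl tartrate, 4 Å molecular sieves, toluene, −50 °C; H2O
Reagents that add atoms: trityl hydroperoxide, OOC(c1ccccc1)(c1ccccc1)c1ccccc1
Why: Tartrate-mediated nucleophilic (Weitz–Scheffer type) epoxidation: the bulky trityl peroxide anion adds only to the unsubstituted enone C=C because the other one is tetrasubstituted and shielded by Br, acetal and ketal, and the sodium tartrate aggregate selects one enantiotopic face, which sets both oxirane carbons.

**Step 5**
Reactants: 7 (1S,6R)-4-bromo-3-(dimethoxymethyl)-5,5-dimethoxy-7-oxabicyclo[4.1.0]hept-3-en-2-one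
Product: 9 (1R,2S,6R)-4-bromo-2-hydroxy-5-oxo-7-oxabicyclo[4.1.0]hept-3-ene-3-carbaldehyde, via anti-epoxy alcohol 8 (not isolated)
Conditions: i-Bu2AlH (1.2 equiv), THF, −78 °C; then 1 M aq. H2SO4, THF, 0 °C to rt
Reagents that add atoms: water, O
Why: Diastereoselective 1,2-reduction followed by acid-catalysed acetal/ketal hydrolysis: aluminium binds the oxirane oxygen and hydride enters from that face, which places the new (S)-carbinol OH anti to the oxirane, and the acid quench then frees both carbonyls of a product that cannot dimerise because it still lacks the propenyl group.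

**Step 6**
Reactants: 9 (1R,2S,6R)-4-bromo-2-hydroxy-5-oxo-7-oxabicyclo[4.1.0]hept-3-ene-3-carbaldehyde
Product: 11 (1S,2S,6R)-4-bromo-2-{[hydroxy(diisopropyl)silyl]oxy}-5-oxo-7-oxabicyclo[4.1.0]hept-3-ene-3-carbaldehyde, via silyl triflate 10 (not isolated)
Conditions: i-Pr2Si(OTf)2 (1.5 equiv), 2,6-lutidine, CH2Cl2, −78 to −20 °C; then aq. NaHCO3
Reagents that add atoms: diisopropylsilyl bis(trifluoromethanesulfonate), CC(C)[Si](OS(=O)(=O)C(F)(F)F)(OS(=O)(=O)C(F)(F)F)C(C)C; water, O
Why: Silyl ether formation with a bis-electrophilic silane: the only hydroxyl attacks the excess bis(triflate) beside a non-nucleophilic base that spares the β-bromoenal, and bicarbonate hydrolysis of the remaining Si–OTf bond gives a hindered silanol that does not self-condense; no stereocentre is touched (the C1 descriptor changes only because of CIP ranking).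

**Step 7**
Reactants: 11 (1S,2S,6R)-4-bromo-2-{[hydroxy(diisopropyl)silyl]oxy}-5-oxo-7-oxabicyclo[4.1.0]hept-3-ene-3-carbaldehyde (2 equiv); 12 (E)-tributyl(prop-1-en-1-yl)stannane (2 equiv)
Product: 16 epoxytwinol A, via dienal silanol 13 (not isolated), via 2H-pyran silanol 14 (not isolated), via bis-silanol dimer 15 (not isolated)
Conditions: Pd2(dba)3 (5 mol %), AsPh3 (20 mol %), toluene (0.5 M), 35 °C; concentrate to ca. 2 M, rt, 48 h, dark; then Et3N·3HF, MeCN, rt
Reagents that add atoms: none
Why: Proposed new method: Stille coupling at the doubly activated C–Br bond (β-bromoenal and α-bromoenone, so zerovalent palladium inserts near room temperature) creates dienal 13 under neutral, non-oxidising conditions, 13 closes by reversible oxa-6π electrocyclisation to 2H-pyran 14 whose C2 epimers interconvert, and two (2R)-14 units, held head to head by a Si–OH···O(H)–Si hydrogen-bonded pair that spans the roughly 6 Å (model estimate) between the two carbinol oxygens of the C2-symmetric adduct, join stepwise (C3–C3′ first, then C6–C6′ of the captodative bis-allyl diradical) on the diene faces anti to oxirane and methyl, which fixes all six new stereocentres from the three already present before fluoride strips the silanols; the closest known reaction types are Stille propenylation of bromo-epoxyquinone derivatives, the alcohol-oxidation-triggered oxa-6π/dimerisation of epoxyquinol dienals and the silanol-assisted formal [4+4] dimerisation of such 2H-pyrans.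

**Compound list**
1 | 2-bromo-1,4-dimethoxybenzene | COc1ccc(OC)c(Br)c1 | starting material
2 | (2-bromo-3,6-dimethoxyphenyl)lithium | COc1ccc(OC)c(Br)c1[Li] | intermediate
3 | 2-bromo-3,6-dimethoxybenzaldehyde | COc1ccc(OC)c(Br)c1C=O | intermediate
4 | 2-bromo-6-hydroxy-3-methoxybenzaldehyde | Oc1ccc(OC)c(Br)c1C=O | intermediate
5 | 3-bromo-2-(dimethoxymethyl)-4-methoxyphenol | Oc1ccc(OC)c(Br)c1C(OC)OC | intermediate
6 | 3-bromo-2-(dimethoxymethyl)-4,4-dimethoxycyclohexa-2,5-dien-1-one | COC(OC)C1=C(Br)C(OC)(OC)C=CC1=O | intermediate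
7 | (1S,6R)-4-bromo-3-(dimethoxymethyl)-5,5-dimethoxy-7-oxabicyclo[4.1.0]hept-3-en-2-one | COC(OC)C1=C(Br)C(OC)(OC)[C@@H]2O[C@@H]2C1=O | intermediate
8 | (1R,2S,6R)-4-bromo-3-(dimethoxymethyl)-5,5-dimethoxy-7-oxabicyclo[4.1.0]hept-3-en-2-ol (OH anti to oxirane) | COC(OC)C1=C(Br)C(OC)(OC)[C@@H]2O[C@@H]2[C@H]1O | intermediate
9 | (1R,2S,6R)-4-bromo-2-hydroxy-5-oxo-7-oxabicyclo[4.1.0]hept-3-ene-3-carbaldehyde (OH anti to oxirane) | O=CC1=C(Br)C(=O)[C@@H]2O[C@@H]2[C@H]1O | intermediate
10 | diisopropyl{[(1S,2S,6R)-4-bromo-3-formyl-5-oxo-7-oxabicyclo[4.1.0]hept-3-en-2-yl]oxy}silyl trifluoromethanesulfonate | O=CC1=C(Br)C(=O)[C@@H]2O[C@@H]2[C@H]1O[Si](OS(=O)(=O)C(F)(F)F)(C(C)C)C(C)C | intermediate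
11 | (1S,2S,6R)-4-bromo-2-{[hydroxy(diisopropyl)silyl]oxy}-5-oxo-7-oxabicyclo[4.1.0]hept-3-ene-3-carbaldehyde | O=CC1=C(Br)C(=O)[C@@H]2O[C@@H]2[C@H]1O[Si](O)(C(C)C)C(C)C | intermediate
12 | (E)-tributyl(prop-1-en-1-yl)stannane | C/C=C/[Sn](CCCC)(CCCC)CCCC | starting material
13 | (1S,2S,6R)-2-{[hydroxy(diisopropyl)silyl]oxy}-5-oxo-4-[(E)-prop-1-en-1-yl]-7-oxabicyclo[4.1.0]hept-3-ene-3-carbaldehyde | O=CC1=C(/C=C/C)C(=O)[C@@H]2O[C@@H]2[C@H]1O[Si](O)(C(C)C)C(C)C | intermediate
14 | 2H-pyran valence tautomer of 13: (2R)-2-methyl-2H-pyran fused at C4–C5 to the epoxy(silyloxy)cyclohexanone; diene C3=C4–C5=C6 exocyclic to the carbocycle; methyl on the oxirane face, silyloxy on the opposite face | C[C@@H]1C=C2C(=O)[C@@H]3O[C@@H]3[C@@H](O[Si](O)(C(C)C)C(C)C)C2=CO1 | intermediate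
15 | epoxytwinol A bis[hydroxy(diisopropyl)silyl] ether (C2-symmetric head-to-head [4+4] dimer of 14) | C[C@H]1O[C@H]2C3=C(C(=O)[C@@H]4O[C@@H]4[C@H]3O[Si](O)(C(C)C)C(C)C)[C@@H]1[C@H]1C3=C([C@H](O[Si](O)(C(C)C)C(C)C)[C@H]4O[C@H]4C3=O)[C@@H]2O[C@@H]1C | intermediate
16 | epoxytwinol A (each half: pyran C2 R, C3 S, C6 S; carbinol S; both oxirane carbons R; OH anti to oxirane) | C[C@H]1O[C@H]2C3=C(C(=O)[C@@H]4O[C@@H]4[C@H]3O)[C@@H]1[C@H]1C3=C([C@H](O)[C@H]4O[C@H]4C3=O)[C@@H]2O[C@@H]1C | target

**Total step count:** 7. **Longest linear sequence:** 7.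

**Three steps most likely to fail**

Step 7. The coupling on the densely functionalised bromo-enal and the dimerisation must work in the same flask. Heat, palladium or tin residues could also erode the kinetic [4+4] adduct in favour of [4+2] dimers.
- The fallback sets out from 7 and comes back at 13. It separates C–C coupling from dimerisation and changes the trigger to carbonyl unmasking.
- Stille coupling of the β-bromoenone 7 with 12 (Pd2(dba)3, AsPh3, toluene, 100 °C) gives the propenyl epoxy ketone F1.
- Reduction with i-Bu2AlH at −78 °C gives the propenyl anti-epoxy alcohol F2.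
- Treatment with i-Pr2Si(OTf)2/2,6-lutidine and then aq. NaHCO3 gives the fully masked alkoxysilanol F3.
- Brief treatment with aq. TFA in CH2Cl2 at 0 °C removes acetal and ketal and releases 13 cold and metal-free. It then electrocyclises, dimerises at high concentration and is desilylated as in step 7.

Step 4. The ee and the sense of induction on a dimethyl ketal that carries an acetal side chain are not secured.
- The fallback sets out from 6 and comes back at 8. It replaces asymmetric induction by resolution.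
- Epoxidation with t-BuOOH/DBU gives the racemic epoxy ketone F4, and i-Bu2AlH gives the racemic anti-epoxy alcohol F5.
- Burkholderia cepacia lipase with vinyl acetate in MTBE acylates the (2S)-enantiomer (large group: the bromoalkenyl side; medium group: the oxirane CH) to the anti-epoxy acetate F6.
- F6 is separated from the unreacted antipode and cleaved with K2CO3/MeOH to 8, which is then hydrolysed with aq. H2SO4 as in step 5.

Step 5. The hydride may enter anti to the oxirane, and the telescoped acid quench may be too harsh.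
- The fallback sets out from 7 and comes back at 8. It accepts the opposite facial selectivity and corrects it by inversion.
- NaBH4/CeCl3 in MeOH at −78 °C gives the syn-epoxy alcohol F7.
- Mitsunobu reaction (4-nitrobenzoic acid, PPh3, DIAD, THF) inverts the carbinol to the anti 4-nitrobenzoate F8.
- K2CO3/MeOH gives 8, which is isolated and hydrolysed separately.

**Further compounds**
F1 | step 7 | propenyl epoxy ketone, (1S,6R)-3-(dimethoxymethyl)-5,5-dimethoxy-4-[(E)-prop-1-en-1-yl]-7-oxabicyclo[4.1.0]hept-3-en-2-one | COC(OC)C1=C(/C=C/C)C(OC)(OC)[C@@H]2O[C@@H]2C1=O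
F2 | step 7 | propenyl anti-epoxy alcohol, (1R,2S,6R)-3-(dimethoxymethyl)-5,5-dimethoxy-4-[(E)-prop-1-en-1-yl]-7-oxabicyclo[4.1.0]hept-3-en-2-ol | COC(OC)C1=C(/C=C/C)C(OC)(OC)[C@@H]2O[C@@H]2[C@H]1O
F3 | step 7 | fully masked alkoxysilanol, hydroxy(diisopropyl)silyl ether of F2 | COC(OC)C1=C(/C=C/C)C(OC)(OC)[C@@H]2O[C@@H]2[C@H]1O[Si](O)(C(C)C)C(C)C
F4 | step 4 | racemic epoxy ketone (1:1 mixture of 7 and its enantiomer) | COC(OC)C1=C(Br)C(OC)(OC)[C@@H]2O[C@@H]2C1=O.COC(OC)C1=C(Br)C(OC)(OC)[C@H]2O[C@H]2C1=O
F5 | step 4 | racemic anti-epoxy alcohol (1:1 mixture of 8 and its enantiomer) | COC(OC)C1=C(Br)C(OC)(OC)[C@@H]2O[C@@H]2[C@H]1O.COC(OC)C1=C(Br)C(OC)(OC)[C@H]2O[C@H]2[C@@H]1O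
F6 | step 4 | anti-epoxy acetate, (1R,2S,6R)-4-bromo-3-(dimethoxymethyl)-5,5-dimethoxy-7-oxabicyclo[4.1.0]hept-3-en-2-yl acetate | COC(OC)C1=C(Br)C(OC)(OC)[C@@H]2O[C@@H]2[C@H]1OC(C)=O
F7 | step 5 | syn-epoxy alcohol, (1R,2R,6R)-4-bromo-3-(dimethoxymethyl)-5,5-dimethoxy-7-oxabicyclo[4.1.0]hept-3-en-2-ol | COC(OC)C1=C(Br)C(OC)(OC)[C@@H]2O[C@@H]2[C@@H]1O
F8 | step 5 | anti 4-nitrobenzoate, (1R,2S,6R)-4-bromo-3-(dimethoxymethyl)-5,5-dimethoxy-7-oxabicyclo[4.1.0]hept-3-en-2-yl 4-nitrobenzoate | COC(OC)C1=C(Br)C(OC)(OC)[C@@H]2O[C@@H]2[C@H]1OC(=O)c1ccc(cc1)[N+](=O)[O-]
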